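**Strategy.** The route rests on contracting the ten-membered carbocycle (C1–C10) to a cyclohexene: olefinic C1 and lactone carbinol C6 lie opposite each other, and a C1–C6 bond leaves C2–C5 in a six-membered ring with C7/C8 and C10/C9 as alkenyl arms. In one operation an alkoxide-driven oxy-Cope rearrangement of this alcohol makes C8–C9, cleaves C1–C6, delivers the ring-cis C1=C10 enoate and both oxygenated stereocentres with O8 and O9 differently protected, and stores a regiospecific C6 enolate as its silyl ether for the lactone. The precursor is a cis-1,2-dialkenylcyclohex-2-enol carrying an (E)-PMB-oxyvinyl arm on C6, a (Z)-silyloxyacrylate arm on C1 and a quinic-acid-derived cis-acetonide at C2/C3.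

Key step: step 13

**Remarks on the chemistry**
- Germacrane numbering (ring C1–C10, lactone carbons C11–C13, ester carbon C14, methyl C15) is used for all ring compounds from 10 onwards.
- The C2/C3 cis-diol is taken from (−)-quinic acid: a 3-methylcyclohexa-2,4-dienone is only the keto tautomer of m-cresol, and cis ring olefins are poor substrates for asymmetric dihydroxylation.
- The acrylate arm is formylated only after the ring ketone has been consumed, because ketone enolates of this series can expel the β-oxygen and aromatise.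
- The C6 silyl enol ether is opened with an alkoxide, not an alkyllithium, to spare the C10 methyl ester.
- C6 is reduced syn to O8 and then inverted in the lactonisation. A cis-diol gives a cis-epoxide only through two inversions at one carbon (halohydrin ester route).
- Assumption: chloride opens the acetoxonium ion of step 19 at C3; opening at C2 would converge on the same epoxide in step 20.

**Route**

Step 1
Reactants: 1 (−)-quinic acid
Product: 2 3,4-O-isopropylidene-1,5-quinide
Conditions: Me2C(OMe)2, TsOH·H2O (cat.), acetone, reflux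
Reagents that add atoms: 2,2-dimethoxypropane, COC(C)(C)OC
Why: Acid-catalysed acetal exchange protects the cis-3,4-diol while the carboxyl lactonises onto the cis 5-hydroxyl; the stereocentres come unchanged from the chiral pool and become C2/C3 of the target.

Step 2
Reactants: 2 3,4-O-isopropylidene-1,5-quinide
Product: 3 triol acetonide (1-CH2OH and free 5-OH)
Conditions: NaBH4, EtOH, 0 °C → rt
Reagents that add atoms: none
Why: Borohydride reduction of the strained bicyclic lactone to the primary alcohol and the free 5-hydroxyl; the acetonide is inert.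

Step 3
Reactants: 3 triol acetonide
Product: 4 (3R,4S,5R)-3-hydroxy-4,5-(isopropylidenedioxy)cyclohexan-1-one
Conditions: NaIO4, H2O (pH 6 buffer), 0 °C → rt
Reagents that add atoms: none
Why: Malaprade glycol cleavage of the only free 1,2-diol (tertiary OH/CH2OH) unveils the ketone with loss of one carbon.

Step 4
Reactants: 4 (3R,4S,5R)-3-hydroxy-4,5-(isopropylidenedioxy)cyclohexan-1-one
Product: 6 (4S,5R)-4,5-(isopropylidenedioxy)cyclohex-2-en-1-one, via mesylate 5 (not isolated)
Conditions: MsCl, Et3N, CH2Cl2, 0 °C → rt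
Reagents that add atoms: none
Why: Mesylation of the β-hydroxyl followed by E1cB elimination gives the enone; the sulfonate is a far better leaving group than the acetal oxygen on the other side.

Step 5
Reactants: 6 (4S,5R)-4,5-(isopropylidenedioxy)cyclohex-2-en-1-one
Product: 7 trimethylsilyl enol ether of (3R,4S,5R)-3-methyl-4,5-(isopropylidenedioxy)cyclohexanone
Conditions: Me2CuLi (from CuI, 2 MeLi), Me3SiCl, THF, −78 °C; then Et3N
Reagents that add atoms: lithium dimethylcuprate, [Li+].C[Cu-]C; chlorotrimethylsilane, C[Si](C)(C)Cl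
Why: Chlorosilane-accelerated Gilman 1,4-addition delivers methyl anti to the neighbouring dioxolane oxygen, and the kinetic enolate is silylated before it can isomerise and expel the acetal oxygen; the methyl-bearing centre is temporary.

Step 6
Reactants: 7 trimethylsilyl enol ether
Product: 8 (4S,5R)-3-methyl-4,5-(isopropylidenedioxy)cyclohex-2-en-1-one
Conditions: Pd(OAc)2 (1 equiv), MeCN, rt
Reagents that add atoms: none
Why: Saegusa–Ito oxidation: the palladium(II) enolate undergoes β-hydride elimination from the methyl-bearing carbon, regenerating the enone with the double-bond position fixed by the silyl enol ether.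

Step 7
Reactants: 8 (4S,5R)-3-methyl-4,5-(isopropylidenedioxy)cyclohex-2-en-1-one; 9 methyl bromoacetate
Product: 10 methyl 2-[(1R,5S,6R)-4-methyl-5,6-(isopropylidenedioxy)-2-oxocyclohex-3-en-1-yl]acetate
Conditions: LDA, THF, −78 °C; then 9, DMPU, −78 °C
Reagents that add atoms: none
Why: Kinetic α′-deprotonation gives the cross-conjugated lithium enolate, which is alkylated (SN2) on the convex face anti to the adjacent C–O bond and sets C1 trans to the acetonide; at −78 °C the enolate should keep its β-oxygen.

Step 8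
Reactants: 11 4-methoxybenzyl alcohol; 12 trichloroethylene
Product: 13 (E)-1,2-dichlorovinyl 4-methoxybenzyl ether
Conditions: KH, THF, 0 °C; then Cl2C=CHCl, rt
Reagents that add atoms: none
Why: Greene ynol ether synthesis: the potassium alkoxide adds to dichloroacetylene formed in situ and gives the (E)-1,2-dichlorovinyl ether.

Step 9
Reactants: 13 (E)-1,2-dichlorovinyl 4-methoxybenzyl ether
Product: 15 4-methoxybenzyl ethynyl ether, via lithium alkynyl ether 14 (not isolated)
Conditions: n-BuLi (2.2 equiv), Et2O, −78 → −40 °C; then MeOH, −78 °C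
Reagents that add atoms: none
Why: Dehydrochlorination and chlorine–lithium exchange give the lithium alkynyl ether, which is protonated cold; the benzylic ynol ether is kept below 0 °C and used at once because such ethers rearrange on warming.

Step 10
Reactants: 15 4-methoxybenzyl ethynyl ether
Product: 17 (E)-1-iodo-2-[(4-methoxybenzyl)oxy]ethene, via alkenylzirconocene 16 (not isolated)
Conditions: Cp2Zr(H)Cl, THF, 0 °C → rt (15 min); then I2, −20 °C
Reagents that add atoms: iodine, II
Why: Schwartz hydrozirconation is syn with zirconium on the terminal carbon and iodinolysis proceeds with retention, so the (E)-β-alkoxyvinyl iodide should result.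

Step 11
Reactants: 17 (E)-1-iodo-2-[(4-methoxybenzyl)oxy]ethene; 10 keto ester
Product: 19 tertiary alcohol with cis arms (C6–OH cis to the acetonide), via alkenyllithium 18 (not isolated)
Conditions: t-BuLi (2 equiv), Et2O, −78 °C; then 10, THF, −78 °C; aq. NaHCO3 at −78 °C
Reagents that add atoms: none
Why: Iodine–lithium exchange with retention gives the (E)-alkenyllithium, which adds 1,2 to the enone carbonyl faster than to the ester; axial attack on the half-chair with the C1 arm pseudo-equatorial, from the face away from the dioxolane, places the new arm cis to the C1 arm and sets C6.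

Step 12
Reactants: 19 tertiary alcohol
Product: 21 oxy-Cope precursor (Z)-silyloxyacrylate, via lithium formyl-ester enolate 20 (not isolated)
Conditions: LDA (2.2 equiv), THF, −78 °C; HCO2CH2CF3, −78 °C; then TBSCl, −78 → 0 °C; pH 7 buffer
Reagents that add atoms: 2,2,2-trifluoroethyl formate, O=COCC(F)(F)F; tert-butyldimethylsilyl chloride, CC(C)(C)[Si](C)(C)Cl
Why: Crossed Claisen formylation of the ester enolate (hydroxyl masked as its lithium alkoxide) gives the chelated lithium enolate of the formyl ester, which is silylated on oxygen to the (Z)-silyloxyacrylate (O cis to CO2Me, trans to C1); the liberated trifluoroethanol reprotonates the tertiary alkoxide, which TBSCl does not silylate at ≤0 °C, and no ketone enolate is ever formed.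

Step 13
Reactants: 21 oxy-Cope precursor
Product: 23 ten-membered C6 trimethylsilyl enol ether (2R,3S,8S,9S), via potassium enolate 22 (not isolated)
Conditions: KH, 18-crown-6, THF, 0 °C → rt; then Me3SiCl/Et3N, −78 °C
Reagents that add atoms: chlorotrimethylsilane, C[Si](C)(C)Cl
Why: Deprotonation gives the potassium alkoxide at C6, whose 1,5-diene (C8=C7–C6–C1–C10=C9) undergoes a charge-accelerated [3,3]-sigmatropic shift in which C8–C9 forms as C1–C6 breaks, and the potassium enolate 22 is silylated on oxygen before it can expel the ether at C8. The closest known reaction type is the anionic oxy-Cope rearrangement of 1,2-divinylcyclohexanols to cyclodec-5-enones with enolate trapping, here assisted by donor oxygens on both bond-forming termini and an ester on C10. No ring is closed head to tail: the cyclohexene is enlarged by four atoms when the two allyl halves of a six-centre chair bond at their termini. C8 and C9 are set by that chair, in which the (E)-enol ether places OPMB and the (Z)-acrylate places OTBS equatorial, while the configurations at C1 and C6 select the enantiomeric chair, giving the 8S,9S (threo) pair. The step needs the chair with ring bond C1–C2 axial (ring-cis C1=C10) and C6–C5 equatorial (E enol ether) rather than the other chair or a boat; the cis relation of the arms allows only axial/equatorial chairs, and the C10 ester disfavours the one with C2 equatorial through 1,2-allylic strain.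

Step 14
Reactants: 23 ten-membered C6 trimethylsilyl enol ether; 24 tert-butyl bromoacetate
Product: 26 C7-alkylated C6 ketone (tert-butyl ester), via lithium enolate 25 (not isolated)
Conditions: t-BuOK (1 equiv), THF, −78 → −40 °C; LiBr; then 24, −78 → −40 °C
Reagents that add atoms: none
Why: tert-Butoxide cleaves the Si–O bond to the enolate with retained geometry without touching the methyl ester; after exchange to lithium the enolate, chelated to the C8 ether oxygen that is cis to O6, is alkylated at C7 anti to C9 (Fráter–Seebach-type anti alkylation of a β-alkoxy enolate), setting C7 (7R by CIP in 26, the arrangement that is 7S in the lactone).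

Step 15
Reactants: 26 C7-alkylated C6 ketone
Product: 27 (6S)-alcohol (O6 syn to O8)
Conditions: Zn(BH4)2, Et2O, −30 °C
Reagents that add atoms: none
Why: Chelation-controlled reduction: zinc bridges the C6 carbonyl and the C8 PMB ether and hydride adds to the chelate to give the 1,3-syn (6S) alcohol, the sense also favoured by Felkin–Anh induction from C7; the tert-butyl ester does not lactonise.

Step 16
Reactants: 27 (6S)-alcohol
Product: 29 trans-fused 6,12-lactone (6R,7S), via C6 mesylate 28 (not isolated)
Conditions: Ms2O, Et3N, DMAP (cat.), CH2Cl2, 0 °C → rt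
Reagents that add atoms: none
Why: The allylic mesylate is displaced intramolecularly by the carbonyl oxygen of the tert-butyl ester (5-exo-tet neighbouring-group lactonisation) with loss of isobutene, so the lactone forms with inversion at C6 and is trans-fused.

Step 17
Reactants: 29 trans-fused 6,12-lactone
Product: 30 13-(dimethylamino) lactone (Mannich base)
Conditions: LDA, THF, −78 °C; CH2=NMe2+ I−, −78 → 0 °C
Reagents that add atoms: N,N-dimethylmethyleneiminium iodide, C=[N+](C)C.[I-]
Why: Mannich reaction of the lactone lithium enolate with Eschenmoser's salt (first stage of the α-methylenation), the electrophile entering anti to C8; the amine masks the future exocyclic methylene against methoxide in step 20 and its C11 centre is temporary.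

Step 18
Reactants: 30 Mannich base
Product: 31 2,3-cis-diol
Conditions: AcOH–H2O (4:1), 40 °C; aq. NaHCO3 work-up
Reagents that add atoms: none
Why: Mild aqueous acid hydrolyses the cis-acetonide while the secondary TBS ether, the PMB ether and the lactone should survive; the amine is carried as its acetate salt.

Step 19
Reactants: 31 2,3-cis-diol
Product: 33 2-acetoxy-3-chloro compound (C3 inverted), via cyclic orthoacetate 32 (not isolated)
Conditions: MeC(OMe)3, PPTS (1.2 equiv), CH2Cl2, rt; evaporate; Me3SiCl, CH2Cl2, 0 °C → rt; aq. NaHCO3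
Reagents that add atoms: trimethyl orthoacetate, COC(C)(OC)OC; chlorotrimethylsilane, C[Si](C)(C)Cl
Why: Kolb–Sharpless halohydrin ester formation: the cyclic orthoacetate ionises to the acetoxonium ion, which chloride opens by SN2 with inversion at the allylic carbon (drawn at C3).

Step 20
Reactants: 33 2-acetoxy-3-chloro compound
Product: 34 2,3-cis-epoxide (2R,3S)
Conditions: K2CO3, MeOH, 0 °C
Reagents that add atoms: none
Why: Methanolysis of the acetate frees the C2 alkoxide, which displaces chloride with a second inversion at C3 (Williamson-type closure), so the cis-diol becomes the cis-epoxide with net retention.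

Step 21
Reactants: 34 2,3-cis-epoxide
Product: 36 α-methylene lactone, via trimethylammonium iodide 35 (not isolated)
Conditions: MeI, MeCN, rt; then aq. NaHCO3/EtOAc
Reagents that add atoms: none
Why: Quaternisation and E1cB elimination of trimethylamine (Hofmann-type) unveil the α-methylene lactone under conditions that leave the vinyl epoxide untouched.

Step 22
Reactants: 36 α-methylene lactone
Product: 37 C8 alcohol
Conditions: DDQ, CH2Cl2–pH 7 buffer, 0 °C
Reagents that add atoms: none
Why: Oxidative PMB cleavage by DDQ (hydride abstraction, then hydrolysis of the oxocarbenium ion) frees only the C8 hydroxyl; silyl ether, epoxide and enoates are inert.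

Step 23
Reactants: 38 angelic acid
Product: 39 (Z)-2-methylbut-2-en-1-ol
Conditions: LiAlH4, Et2O, 0 °C
Reagents that add atoms: none
Why: Hydride reduction of the acid to the allylic alcohol with retention of the (Z)-olefin.

Step 24
Reactants: 39 (Z)-2-methylbut-2-en-1-ol
Product: 40 (2S,3R)-2,3-epoxy-2-methylbutan-1-ol
Conditions: Ti(OiPr)4, L-(+)-DIPT, t-BuOOH, 4 Å MS, CH2Cl2, −20 °C
Reagents that add atoms: tert-butyl hydroperoxide, CC(C)(C)OO
Why: Sharpless asymmetric epoxidation; with the hydroxymethyl drawn bottom right the L-(+)-tartrate delivers oxygen to the bottom face, which corresponds to the (2S,3R)-epoxy alcohol.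

Step 25
Reactants: 40 (2S,3R)-2,3-epoxy-2-methylbutan-1-ol
Product: 41 (2R,3R)-2,3-dimethyloxirane-2-carboxylic acid (epoxyangelic acid)
Conditions: RuCl3 (cat.), NaIO4, CCl4–MeCN–H2O, rt
Reagents that add atoms: sodium periodate, [Na+].[O-][I](=O)(=O)=O; water, O
Why: Sharpless ruthenium tetroxide oxidation of the primary alcohol to the acid; the descriptor at C2 changes to R without any change in space.

Step 26
Reactants: 37 C8 alcohol; 41 epoxyangelic acid
Product: 43 C8 epoxyangelate C9 TBS ether, via mixed anhydride 42 (not isolated)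
Conditions: 41, 2,4,6-Cl3C6H2COCl, Et3N, toluene, rt; then 37, DMAP, toluene, rt → 40 °C
Reagents that add atoms: none
Why: Yamaguchi esterification: the mixed anhydride acylates DMAP and then the hindered C8 hydroxyl with retention at C8; the acid has no enolisable α-hydrogen.

Step 27
Reactants: 43 C8 epoxyangelate C9 TBS ether
Product: 44 CNP0291485.1 (target)
Conditions: HF·pyridine, pyridine, THF, 0 °C → rt
Reagents that add atoms: none
Why: Buffered fluoride cleaves the secondary TBS ether at C9 (Si–F bond formation) and should neither open the epoxides nor move the ester.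

**Compound list**

1 | (−)-quinic acid, (1S,3R,4S,5R)-1,3,4,5-tetrahydroxycyclohexanecarboxylic acid | C1[C@H]([C@H]([C@@H](C[C@@]1(C(=O)O)O)O)O)O | starting material
2 | 3,4-O-isopropylidene-1,5-quinide (cis-3,4-acetonide, lactone to O5) | C1[C@@H]2[C@H]([C@H]3C[C@@]1(C(=O)O3)O)OC(C)(C)O2 | intermediate
3 | triol acetonide (lactone of 2 reduced to 1-CH2OH and 5-OH) | C1[C@@H]2[C@H]([C@H](O)C[C@@]1(CO)O)OC(C)(C)O2 | intermediate
4 | (3R,4S,5R)-3-hydroxy-4,5-(isopropylidenedioxy)cyclohexan-1-one | C1[C@@H]2[C@H]([C@H](O)CC1=O)OC(C)(C)O2 | intermediate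
5 | 3-O-mesylate of 4 | C1[C@@H]2[C@H]([C@H](OS(C)(=O)=O)CC1=O)OC(C)(C)O2 | intermediate
6 | (4S,5R)-4,5-(isopropylidenedioxy)cyclohex-2-en-1-one | O=C1C=C[C@@H]2OC(C)(C)O[C@@H]2C1 | intermediate
7 | trimethylsilyl enol ether of (3R,4S,5R)-3-methyl-4,5-(isopropylidenedioxy)cyclohexanone (methyl trans to the dioxolane) | C[Si](C)(C)OC1=C[C@@H](C)[C@@H]2OC(C)(C)O[C@@H]2C1 | intermediate
8 | (4S,5R)-3-methyl-4,5-(isopropylidenedioxy)cyclohex-2-en-1-one | O=C1C=C(C)[C@@H]2OC(C)(C)O[C@@H]2C1 | intermediate
9 | methyl bromoacetate | COC(=O)CBr | starting material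
10 | methyl 2-[(1R,5S,6R)-4-methyl-5,6-(isopropylidenedioxy)-2-oxocyclohex-3-en-1-yl]acetate (side chain trans to the acetonide) | O=C1C=C(C)[C@@H]2OC(C)(C)O[C@@H]2[C@H]1CC(=O)OC | intermediate
11 | 4-methoxybenzyl alcohol | COc1ccc(CO)cc1 | starting material
12 | trichloroethylene | ClC=C(Cl)Cl | starting material
13 | (E)-1,2-dichlorovinyl 4-methoxybenzyl ether | COc1ccc(CO/C(Cl)=C\Cl)cc1 | intermediate
14 | lithium [(4-methoxybenzyl)oxy]acetylide | COc1ccc(COC#C[Li])cc1 | intermediate
15 | 4-methoxybenzyl ethynyl ether | COc1ccc(COC#C)cc1 | intermediate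
16 | chloro{(E)-2-[(4-methoxybenzyl)oxy]vinyl}zirconocene | COc1ccc(CO/C=C/[Zr](Cl)(C2C=CC=C2)C2C=CC=C2)cc1 | intermediate
17 | (E)-1-iodo-2-[(4-methoxybenzyl)oxy]ethene | COc1ccc(CO/C=C/I)cc1 | intermediate
18 | (E)-2-[(4-methoxybenzyl)oxy]vinyllithium | COc1ccc(CO/C=C/[Li])cc1 | intermediate
19 | tertiary alcohol: C6–OH cis to the acetonide, (E)-PMB-oxyvinyl arm on C6 and CH2CO2Me arm on C1 cis to each other | O[C@]1(/C=C/OCc2ccc(OC)cc2)C=C(C)[C@@H]2OC(C)(C)O[C@@H]2[C@H]1CC(=O)OC | intermediate
20 | lithium (Z)-enolate of the C10-formyl ester (free C6–OH) | O[C@]1(/C=C/OCc2ccc(OC)cc2)C=C(C)[C@@H]2OC(C)(C)O[C@@H]2[C@H]1/C(C(=O)OC)=C/O[Li] | intermediate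
21 | oxy-Cope precursor: cis-dialkenylcyclohexenol with (E)-PMB-oxyvinyl and (Z)-TBS-oxyacrylate arms | O[C@]1(/C=C/OCc2ccc(OC)cc2)C=C(C)[C@@H]2OC(C)(C)O[C@@H]2[C@H]1/C(C(=O)OC)=C/O[Si](C)(C)C(C)(C)C | intermediate
22 | potassium C6 enolate of the ten-membered ring | [C@H]1(O[Si](C)(C)C(C)(C)C)/C(C(=O)OC)=C\[C@H]3OC(C)(C)O[C@H]3/C(C)=C\C(O[K])=C\[C@@H]1OCc2ccc(OC)cc2 | intermediate
23 | ten-membered C6 trimethylsilyl enol ether (ring-trans C6=C7, ring-cis C1=C10 and C4=C5, 2R,3S-acetonide, 8S-OPMB, 9S-OTBS) | [C@H]1(O[Si](C)(C)C(C)(C)C)/C(C(=O)OC)=C\[C@H]3OC(C)(C)O[C@H]3/C(C)=C\C(O[Si](C)(C)C)=C\[C@@H]1OCc2ccc(OC)cc2 | intermediate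
24 | tert-butyl bromoacetate | CC(C)(C)OC(=O)CBr | starting material
25 | lithium C6 enolate of the ten-membered ring | [C@H]1(O[Si](C)(C)C(C)(C)C)/C(C(=O)OC)=C\[C@H]3OC(C)(C)O[C@H]3/C(C)=C\C(O[Li])=C\[C@@H]1OCc2ccc(OC)cc2 | intermediate
26 | C6 ketone with C7–CH2CO2t-Bu (side chain anti to C9; 7R by CIP) | [C@H]1(O[Si](C)(C)C(C)(C)C)/C(C(=O)OC)=C\[C@H]3OC(C)(C)O[C@H]3/C(C)=C\C(=O)[C@H](CC(=O)OC(C)(C)C)[C@@H]1OCc2ccc(OC)cc2 | intermediate
27 | (6S,7S,8S,9S)-C6 alcohol (O6 syn to O8) | [C@H]1(O[Si](C)(C)C(C)(C)C)/C(C(=O)OC)=C\[C@H]3OC(C)(C)O[C@H]3/C(C)=C\[C@H](O)[C@H](CC(=O)OC(C)(C)C)[C@@H]1OCc2ccc(OC)cc2 | intermediate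
28 | C6 mesylate of 27 | [C@H]1(O[Si](C)(C)C(C)(C)C)/C(C(=O)OC)=C\[C@H]3OC(C)(C)O[C@H]3/C(C)=C\[C@H](OS(C)(=O)=O)[C@H](CC(=O)OC(C)(C)C)[C@@H]1OCc2ccc(OC)cc2 | intermediate
29 | trans-fused 6,12-lactone (6R,7S), C11 = CH2 | [C@H]1(O[Si](C)(C)C(C)(C)C)/C(C(=O)OC)=C\[C@H]3OC(C)(C)O[C@H]3/C(C)=C\[C@H]4OC(=O)C[C@@H]4[C@@H]1OCc2ccc(OC)cc2 | intermediate
30 | Mannich base: C11–CH2NMe2 trans to C8 on the lactone | [C@H]1(O[Si](C)(C)C(C)(C)C)/C(C(=O)OC)=C\[C@H]3OC(C)(C)O[C@H]3/C(C)=C\[C@H]4OC(=O)[C@@H](CN(C)C)[C@@H]4[C@@H]1OCc2ccc(OC)cc2 | intermediate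
31 | 2,3-cis-diol of 30 | [C@H]1(O[Si](C)(C)C(C)(C)C)/C(C(=O)OC)=C\[C@@H](O)[C@@H](O)/C(C)=C\[C@H]4OC(=O)[C@@H](CN(C)C)[C@@H]4[C@@H]1OCc2ccc(OC)cc2 | intermediate
32 | 2,3-cyclic methyl orthoacetate | [C@H]1(O[Si](C)(C)C(C)(C)C)/C(C(=O)OC)=C\[C@H]3OC(C)(OC)O[C@H]3/C(C)=C\[C@H]4OC(=O)[C@@H](CN(C)C)[C@@H]4[C@@H]1OCc2ccc(OC)cc2 | intermediate
33 | 2-acetoxy-3-chloro compound (chloride trans to the acetate) | [C@H]1(O[Si](C)(C)C(C)(C)C)/C(C(=O)OC)=C\[C@@H](OC(C)=O)[C@H](Cl)/C(C)=C\[C@H]4OC(=O)[C@@H](CN(C)C)[C@@H]4[C@@H]1OCc2ccc(OC)cc2 | intermediate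
34 | (2R,3S)-cis-epoxide with Mannich-base lactone | [C@H]1(O[Si](C)(C)C(C)(C)C)/C(C(=O)OC)=C\[C@H]3O[C@H]3/C(C)=C\[C@H]4OC(=O)[C@@H](CN(C)C)[C@@H]4[C@@H]1OCc2ccc(OC)cc2 | intermediate
35 | trimethylammonium iodide of 34 | [C@H]1(O[Si](C)(C)C(C)(C)C)/C(C(=O)OC)=C\[C@H]3O[C@H]3/C(C)=C\[C@H]4OC(=O)[C@@H](C[N+](C)(C)C)[C@@H]4[C@@H]1OCc2ccc(OC)cc2.[I-] | intermediate
36 | α-methylene lactone with 8-OPMB and 9-OTBS | [C@H]1(O[Si](C)(C)C(C)(C)C)/C(C(=O)OC)=C\[C@H]3O[C@H]3/C(C)=C\[C@H]4OC(=O)C(=C)[C@@H]4[C@@H]1OCc2ccc(OC)cc2 | intermediate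
37 | C8 alcohol (9-OTBS) | [C@H]1(O[Si](C)(C)C(C)(C)C)/C(C(=O)OC)=C\[C@H]3O[C@H]3/C(C)=C\[C@H]4OC(=O)C(=C)[C@@H]4[C@@H]1O | intermediate
38 | angelic acid, (Z)-2-methylbut-2-enoic acid | C/C=C(/C)C(=O)O | starting material
39 | (Z)-2-methylbut-2-en-1-ol | C/C=C(/C)CO | intermediate
40 | (2S,3R)-2,3-epoxy-2-methylbutan-1-ol | OC[C@]1(C)O[C@@H]1C | intermediate
41 | (2R,3R)-2,3-dimethyloxirane-2-carboxylic acid | OC(=O)[C@]1(C)O[C@@H]1C | intermediate
42 | mixed anhydride of 41 with 2,4,6-trichlorobenzoic acid | O=C(OC(=O)c1c(Cl)cc(Cl)cc1Cl)[C@]1(C)O[C@@H]1C | intermediate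
43 | C8 (2R,3R)-epoxyangelate, C9 TBS ether | [C@H]1(O[Si](C)(C)C(C)(C)C)/C(C(=O)OC)=C\[C@H]3O[C@H]3/C(C)=C\[C@H]4OC(=O)C(=C)[C@@H]4[C@@H]1OC(=O)[C@]5(C)O[C@@H]5C | intermediate
44 | CNP0291485.1: (2R,3S,6R,7S,8S,9S)-2,3-epoxy-9-hydroxy-8-[(2R,3R)-epoxyangeloyloxy]germacra-1(10),4,11(13)-trien-6,12-olide 14-methyl ester | C=C1C(=O)O[C@@H]2/C=C(/C)[C@@H]3O[C@@H]3/C=C(/C(=O)OC)[C@H](O)[C@@H](OC(=O)[C@]3(C)O[C@@H]3C)[C@@H]12 | target

**Step count.** 27 steps in total. Longest linear sequence: 21 steps (steps 1–7, 11–22, 26, 27); steps 8–10 and 23–25 are side branches.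

**Steps most likely to fail**

Step 13 (ring expansion). The alkoxide may transfer silicon from the silyloxyacrylate or lactonise onto the ester before it rearranges; a boat or the other chair would erode the C8/C9 pair and the olefin geometry; and the enolate may lose the C8 ether before it is silylated. Fallback (neutral siloxy-Cope, known chemistry): setting out from 21, silylation with N-(trimethylsilyl)imidazole in CH2Cl2 gives the trimethylsilyl ether of the precursor F1. Thermolysis of F1 (toluene, sealed vessel, 130–150 °C, base-washed glass) should pass through the same chair without any anionic species and place silicon on the enol oxygen, so the route is rejoined at 23.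

Step 14 (C7 alkylation). If the enolate reacts through the non-chelated conformer with H8 eclipsing the enolate, the electrophile enters on the other face and the C7 epimer forms; E1cB loss of the C8 ether competes as well. Fallback (hydrogen introduced last, known chemistry): setting out from 23, Mukaiyama aldol addition to tert-butyl glyoxylate (BF3·OEt2, CH2Cl2, −78 °C) gives the aldol adduct F2, whose two new centres are inconsequential. Dehydration with Burgess reagent gives the (E)-alkylidene ketone F3. Conjugate reduction with Stryker's reagent, followed by kinetic protonation of the enolate at C7 on the open face anti to C9, should set the same C7 configuration and rejoin the route at 26.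

Step 11 (carbonyl addition). Equatorial attack would give the trans-dialkenyl alcohol, the basic alkenyllithium may enolise the ketone, and the ynol-ether-derived reagents may decompose before use. Fallback (arm built stepwise, known chemistry): setting out from 10, ethynylmagnesium bromide (THF, −78 °C), a small nucleophile with a strong preference for axial attack, gives the propargylic alcohol F4. Zirconocene-catalysed hydroboration with pinacolborane gives the (E)-alkenylboronate F5. Copper(II) acetate-promoted oxidative coupling of F5 with 4-methoxybenzyl alcohol 11 (Chan–Lam-type etherification with retention of olefin geometry) rejoins the route at 19.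

**Further compounds**

F1 | step 13 | trimethylsilyl ether of precursor 21 | C[Si](C)(C)O[C@]1(/C=C/OCc2ccc(OC)cc2)C=C(C)[C@@H]2OC(C)(C)O[C@@H]2[C@H]1/C(C(=O)OC)=C/O[Si](C)(C)C(C)(C)C
F2 | step 14 | aldol adduct of 23 with tert-butyl glyoxylate (C6 ketone, C7–CH(OH)CO2t-Bu, epimer mixture at C7 and C11) | [C@H]1(O[Si](C)(C)C(C)(C)C)/C(C(=O)OC)=C\[C@H]3OC(C)(C)O[C@H]3/C(C)=C\C(=O)C(C(O)C(=O)OC(C)(C)C)[C@@H]1OCc2ccc(OC)cc2
F3 | step 14 | (E)-7(11)-alkylidene C6 ketone | [C@H]1(O[Si](C)(C)C(C)(C)C)/C(C(=O)OC)=C\[C@H]3OC(C)(C)O[C@H]3/C(C)=C\C(=O)/C(=C/C(=O)OC(C)(C)C)[C@@H]1OCc2ccc(OC)cc2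
F4 | step 11 | C6-ethynyl tertiary alcohol (ethynyl cis to the C1 arm) | O[C@]1(C#C)C=C(C)[C@@H]2OC(C)(C)O[C@@H]2[C@H]1CC(=O)OC
F5 | step 11 | (E)-alkenyl pinacolboronate on C6 | O[C@]1(/C=C/B2OC(C)(C)C(C)(C)O2)C=C(C)[C@@H]2OC(C)(C)O[C@@H]2[C@H]1CC(=O)OC
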